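The north-west run, with half the substrate of the south-east run and colder at 15 °C against 20 °C, stood at 24% at 2.50 min and was still climbing. The south-east run, which is the asked flask followed so far, stood at 24% at 3.00 min and at 25% at 8.00 min.

| setting | south-east | north-west | flask |
|---|---|---|---|
| substrate | 0.36 M | 0.18 M | 0.36 M |
| free catalyst | 0.18 mM | 0.18 mM | 0.18 mM |
| temperature | 20 °C | 15 °C | 20 °C |
| remark | the very flask that is asked about, followed so far | run made earlier |  |
| time |  |  | 12 min |

| run | time / min | target / % |
|---|---|---|
| south-east | 0.500 | 9 |
| south-east | 1.33 | 15 |
| south-east | 3.00 | 24 |
| south-east | 8.00 | 25 |
| north-west | 0.333 | 2 |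
| north-west | 0.833 | 10 |
| north-west | 1.50 | 17 |
| north-west | 2.50 | 24 |

(standard deviation of a reading: 1.5 percentage points)

- target, in percent of the substrate first charged, at 12 min
- the option that brings most further target ("none" if no option brings more than 2 percentage points) (larch / birch / maple / cedar / none)
- target present, with what was taken out counted in, in percent of the substrate first charged, after larch
- target present, with what was taken out counted in, in percent of the substrate first charged, after cedar

- larch: at 12 min take out 90% of the target then present, then wait 4.0 min
- birch: change nothing and wait 4.0 min more
- maple: at 12 min add free catalyst, 100% of the amount charged, then wait 4.0 min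
- cedar: at 12 min raise the temperature by 15 K, then wait 4.0 min

- target that was removed still counts
- additions bring no volume worth counting

The south-east flask has stopped, and we read the stop as a clock. Taking 25% as its plateau and the reading at 1.33 min:

stopping half-life = time × ln(2) / ln(plateau / (plateau − target)) = 1.01 min

This stopping half-life, the time in which the gap between target and plateau halves, is a reading and carries the scatter. Counted on this south-east clock, which the colder and more dilute north-west run need not keep, the north-west run's last reading lies at 2.48 such half-lives, earlier than the last south-east reading at 7.92. Its climb therefore says nothing against a clock, and the two runs may simply have been watched to different stages.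

The readings can't separate a balance from a dying free catalyst, that is, thermodynamic from kinetic control. We bet on the dying catalyst, and then:

half-lives behind the flask at 12 min = 11.9

working share of the catalyst then = 0.0257%

share of a fresh charge's work done in 4.0 min = 93.6%

So we expect about 25% at 12 min, with larch and cedar staying there. Maple is our choice, provided something stands in the flask for fresh catalyst to convert.

The forecast agrees on 25% but chooses larch, with 41% after larch and 18% after cedar: “Waiting or adding catalyst then gains nothing.”

The flask gives 25.8% at 12 min, 25.8% after larch and 25.8% after cedar, while birch adds 0 percentage points and maple adds 12 points.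

    2 substrate → homo dimer (k = 0.100 /M/s, Ea = 67.0 kJ/mol)
    substrate → uncatalysed product (k = 0.0130 /s, Ea = 80.0 kJ/mol)
    free catalyst + intermediate → free catalyst + target (k = 65.0 /M/s, Ea = 50.0 kJ/mol)
    substrate → intermediate (k = 0.0380 /s, Ea = 71.0 kJ/mol)
    free catalyst → spent catalyst (k = 0.0120 /s, Ea = 75.0 kJ/mol)
    (constants at 20 °C)

At 12 min the flask has 11.9 of our stopping half-lives of 1.01 min behind it, a count read from scattered readings, and the flask holds 0.0177% of its catalyst in working form. The neighbour charged with 1.1 × 10⁻⁴ M of free catalyst shows the same 0.0177% at 12.0 min, and its target stands at 18.3%. Free catalyst has a half-life of 0.96 min by its loss to spent catalyst alone, shorter than the 1.1 min of intermediate by its conversion to target at 0.163 min. At 12.0 min the flask holds 0.0177% free catalyst beside 20.6% intermediate.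

Readings and results are simulated on assumed constants; the scatter is artificial.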